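(The rate constants are assumed; the rest is arithmetic.)

Alpha holds twice the catalyst of beta, so before the next run we ask which charge is enough.

    partner + free catalyst ⇌ catalyst intermediate A (K1 = 2500 M⁻¹, k1 = 28000 M⁻¹ s⁻¹)
    starting material + catalyst intermediate A → catalyst intermediate B (k2 = 17000 M⁻¹ s⁻¹)
    catalyst intermediate B → free catalyst + product (k3 = 7.6 s⁻¹)
    solid substrate ⇌ starting material, rate k4*(cs4 - [starting material]) while solid is left; crystals form when [starting material] > cs4 (cs4 = 0.18 mM, k4 = 0.097 s⁻¹)

common to all: solid substrate 0.50 mM; partner 0.500 mM (in portions, 4); time 8.0 min
- epsilon: free catalyst 2.5 µM; the portions of partner follow each other after 8.0 s, the first at the start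
- beta: free catalyst 4.0 µM; the portions of partner follow each other after 8.0 s, the first at the start
- gamma: free catalyst 6.0 µM; the portions of partner follow each other after 8.0 s, the first at the start
- alpha: free catalyst 8.0 µM; the portions of partner follow each other after 8.0 s, the first at the start

- [product] at the end for epsilon, beta, gamma, alpha, in this order
- how that number moves from the first to the last of them (falls, then rises / hardly changes / rises, then falls / rises all the way / falls all the way)

- solid, in amounts per volume of the solution: solid substrate
- at the start none of the solid substrate is in solution
- "hardly changes" means that all values lie within two and a half points (for a concentration: within two and a half percent of the largest)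
- run time (epsilon): 8.0 min

Our aim is to leave less than 3.00% of the partner at the end, with the smallest of these charges.

Partner and solid substrate are charged equally, so once the solid is gone, partner and starting material stand equal, and we let c stand for both. One turnover of one catalyst then costs three waits: a fixed 0.132 s, then 0.0945 mM·s divided by c, then a term divided by c squared.

The last term comes from binding. Catalyst intermediate A falls back at 11.2 s⁻¹, faster than starting material takes it even at the solubility, 3.06 s⁻¹. So binding runs near a pre-equilibrium, though the two rates differ by a factor of only 3.66 at the solubility. The coefficient is the tail price, 0.02353 mM^2 s: the reciprocal of the binding constant times the rate constant of the attack on catalyst intermediate A.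

A flask's speed is its catalyst divided by the cost. What a flask can buy is therefore its catalyst-time, the catalyst charge times the run time.

Summed from the charge down to c, the cost is an overhead plus the tail price over c. The overhead holds the fixed wait over the whole charge and a logarithm that grows slowly. We freeze that logarithm at the aim, which gives 0.397 mM·s. While solid is left, starting material stands lower than partner and turnovers cost more. As a rough estimate, we let the tail price, counted from the very start, stand for that. So c is the tail price divided by the difference between catalyst-time and overhead.

| Flask | Catalyst-time | Partner left | Product |
|---|---|---|---|
| epsilon | 1.20 mM·s | 5.86% | 0.471 mM |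
| beta | 1.92 mM·s | 3.09% | 0.485 mM |
| gamma | 2.88 mM·s | 1.90% | 0.491 mM |
| alpha | 3.84 mM·s | 1.37% | 0.493 mM |

By this reckoning beta stays just above the aim and gamma falls below it, so we would charge gamma's 6.0 µM.

The forecast gave 0.469 mM, 0.483 mM, 0.489 mM and 0.492 mM, and called the row rises all the way, since the “spread of about 0.023 mM exceeds the 2.5% band”.

The simulation gives 0.469 mM, 0.483 mM, 0.489 mM and 0.492 mM, and the row rises all the way. Beta leaves 3.4% of its partner and gamma 2.1%.

In epsilon at 8.00 min the forward binding step alone halves partner in 0.18 min, much shorter than the run, and still 6.2% of the partner stands unbound beside 6.84% of the catalyst as catalyst intermediate A. Alpha at 4.00 min has spent 1.92 mM·s of catalyst-time, the same as beta at its end, so the tail price gives both 3.09%, and the readings are 3.67% for alpha and 3.40% for beta.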